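The ratio I carry through Tuesday's flask is bis adduct standing per unit of substrate lost. At 120 min it reads 0.271, and I call it the bis share. Reagent is charged at 3 equiv, so I keep the books on the substrate, the limiting reagent.

all flasks: substrate 0.15 M
- Tuesday's: reagent 3 equiv; temperature 25 °C; the very flask that is asked about, followed so far
- Sunday's: reagent 3 equiv; temperature 10 °C; run made earlier
- flask: reagent 3.00 equiv; temperature 25 °C; time 2.0 h

| run | time / min | bis adduct / % | substrate / % |
|---|---|---|---|
| Tuesday's | 15.0 | 17.0 | 44.6 |
| Tuesday's | 40.0 | 22.9 | 17.1 |
| Tuesday's | 80.0 | 26.5 | 3.6 |
| Tuesday's | 120 | 27.0 | 0.3 |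
| Sunday's | 30.0 | 14.4 | 55.5 |
| Sunday's | 80.0 | 25.5 | 27.0 |
| Sunday's | 180 | 24.5 | 9.7 |
| Sunday's | 240 | 19.5 | 3.4 |

(each reading ± 1 percentage point)

- bis adduct, in percent of the substrate first charged, at 2.0 h
- the option that brings most further bis adduct ("none" if no option brings more than 2 percentage points) (gamma / epsilon / eta / theta / none)
- bis adduct present, with what was taken out counted in, in percent of the substrate first charged, after eta
- bis adduct present, with what was taken out counted in, in percent of the substrate first charged, after theta

- gamma: at 2.0 h add reagent, 100% of the amount charged, then wait 2.0 h
- epsilon: at 2.0 h raise the temperature by 25 K, then wait 2.0 h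
- eta: at 2.0 h take out 90% of the bis adduct then present, then wait 2.0 h
- theta: change nothing and wait 2.0 h more

- what is taken out of bis adduct is counted as made
- additions bring no volume worth counting

The ledger of Tuesday's flask at 120 min has 0.3% of the substrate still there and 27.0% as bis adduct, and it leaves 72.7% unread. The bis share there read 0.276 at 40.0 min, so within the scatter it stands still. In Sunday's colder flask it falls from 0.349 at 80.0 min to 0.202 at 240 min. I read this as bis adduct in balance with an unseen partner, a balance that lies further toward bis adduct when warm.

The small thing is what waiting can still add. The last substrate reading is under the scatter, so I extend the earlier first-order fall and get 0.765% left at 2.0 h. Multiplied by the bis share, that is a correction of 0.21 percentage points, less than the margin of 2 points. So I commit to about 27.0% now, nothing useful from theta or from gamma, and a gain from epsilon, with eta second; the readings do not size either gain.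

The forecast gives 27% now, 27.5% after eta and 27% after theta, and it names gamma, holding that “Waiting, heating or removing product therefore changes little”. We part on the option.

The flask gives 26.2% at 2.0 h, 26.4% after theta and 35.6% after eta. The gains are 0.47 points for gamma, 9.4 points for eta and 15 points for epsilon, so the best option is epsilon.

    substrate → decomposition product (k = 1.90 × 10⁻⁴ /min, Ea = 100 kJ/mol)
    reagent + mono adduct → bis adduct + by-product (k = 0.400 /M/min, Ea = 64.0 kJ/mol)
    substrate + reagent → mono adduct + by-product (k = 0.130 /M/min, Ea = 49.0 kJ/mol)
    mono adduct → side product (k = 0.170 /min, Ea = 80.0 kJ/mol)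
    bis adduct ⇌ isomer of the product (K = 0.640, k = 0.0420 /min, Ea = 84.0 kJ/mol, ΔH = −87.0 kJ/mol)
    (constants at 25 °C)

Mono adduct has a half-life of 4.1 min on its way to side product, shorter than the substrate's 15 min by its reaction with reagent at 13.2 min. At 120 min this flask holds mono adduct at 0.173%, side product at 55.3%, isomer of the product at 16.6% and decomposition product at 0.429%, and with the bis adduct and the substrate left these close the ledger. The bis share of this flask comes to 0.265, and on the 1.3% of substrate left it gives 0.35 points against the 0.23 points that theta brings. In the same flask with 12.0 equiv of reagent, the bis share reaches 0.484.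

The earlier runs and the new flask are simulated from invented constants, noise included.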